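Which of Z, L and Q held most of the Z at the end of each flask, and how much?

    J + G + L → G + Q (k1 = 1.03 L² mol⁻² s⁻¹)
    G + Q ⇌ G.Q (K2 = 1.81 L mol⁻¹, k2 = 0.00687 L mol⁻¹ s⁻¹)
    Z + D → Z.D (k3 = 8.97 × 10⁻⁴ L mol⁻¹ s⁻¹)
    Z + G ⇌ G + L (K4 = 0.380, k4 = 1.53 L mol⁻¹ s⁻¹)

- south-west: Z 0.80 M; J 2.10 M; D 0.240 M; G 0.80 mM; time 4.0 h
- north: Z 0.80 M; J 0.840 M; D 0.240 M; G 0.80 mM; time 4.0 h

* which of these there is most of at the end, counted by the Z in it, south-west (Z / L / Q)
* which of these there is most of at the end, counted by the Z in it, north (Z / L / Q)
* amount of the one of these that there is most of at the end, in percent of the Z charged, south-west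
* amount of the one of these that there is most of at the end, in percent of the Z charged, north

- amounts and yields of Q count G.Q too
- run time (south-west): 4.0 h

I looked for the concentration that set the order of the rate, and it was L. In north, Z and L reached their ratio with a half-time of 0.0433 h, faster than the 0.28 h half-life of L on the way to Q. So I held L at its equilibrium share of the pool Z + L:

share of L = 27.5%

D has a half-life of 0.268 h against Z as charged, shorter than the run. So in my reckoning for both flasks I let D take its full 30.0% of the Z early, an assumption that gave Q a ceiling of 70.0%. With Q at that level, the free share of G is: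

free G = 49.7%

With J and G held, the pool drains pseudo-first-order:

north: T = 1.03 L² mol⁻² s⁻¹ × 0.840 M × 0.80 mM × 27.5% × 49.7% × 4.0 h = 1.36

south-west: T = 3.41

This T, the run time counted in lifetimes of the pool against the drain to Q, leaves exp(−T) of the pool undrained. Q is therefore 52.1% in north and 67.7% in south-west, first in both.

Was one number enough? That Q costs north 49.6% of its J, so T ran high there, while G taken at its late share ran low early on. I kept T anyway.

The forecast also put Q first in both flasks, at 70% in south-west and 51% in north, with free G “progressively tied up as G.Q”. My south-west figure was lower and my north figure higher.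

The flasks gave Q first, 70.4% in south-west and 51.5% in north. North ended with Z.D at 28.6% and D at 4.50% of its charge, but south-west ended with Z.D at 25.5%, less than the share I had allowed, and D at 14.9% of its charge. Ten times the run makes T 13.6 in north, which leaves hardly any of the pool undrained and puts Q at 70.0%; north held 69.9% after 40.0 h.

A flask like north with 2.0 × 10⁻⁴ M of G has T = 0.341, which gives Q 20.2% and Z 36.1%, so Z leads. That flask gave Z first, at 33.4%, with Q at 25.6%.

(The numbers of this flask come from no measurement; the flask was simulated.)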